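We hold one closed, stirred flask at constant temperature and look at its catalyst E at the moment 20% of the Q is converted.

Q 0.0050 M; L 0.500 mM; E 0.30 mM; D 62 µM

    Q + E → Q.E (k1 = 89 L mol⁻¹ s⁻¹)
    Q.E → E + X (k2 = 51 s⁻¹)
    Q.E + L → Q.E.L (k3 = 4700 L mol⁻¹ s⁻¹)
    E + D → E.D (k4 = 55000 L mol⁻¹ s⁻¹)

1. the form that holds most of the catalyst when 20% of the Q are converted (E / E.D / Q.E / Q.E.L)
2. its share of the catalyst then
3. apparent order in E when 20% of the Q are converted (percent change of the rate of making X for one percent more E charged)
4. factor on the rate of making X when 20% of the Q are converted if E is charged twice over

We keep a ledger of the 0.30 mM of E charged. The first entry is D, the limiting reagent of its step, since its charge is smaller than that of E. At the start each E meets D at 3.4 s⁻¹ and Q at 0.45 s⁻¹, so D takes E faster than Q does. D has no other step, so we book 62 µM as E.D.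

The second entry is a leak. Each Q.E either releases E and X or is caught by L. We call the rate constant of catching over that of release the selectivity factor, s = 92.2 L mol⁻¹; s times [L] is the Q.E.L made per X made. With L as charged that is 0.0461, so of the 1.00 mM of Q converted we book 44.0 µM as Q.E.L.

The third entry is Q.E itself, made from Q at 4.00 mM and released at 51 s⁻¹, which comes to 1.35 µM. The books close with 193 µM of free E, or 64.2%, the resting state.

Q.E breaks up much faster than E takes up Q, so at a set conversion we let the rate follow free E. We take the first two entries as unchanged by a larger charge of E. That gives an order of 1.55 and a factor of 2.55 on doubling.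

The forecast says E at 65%, order 1.53, factor 2.53, since “these losses are essentially fixed amounts at a given conversion”. Our share lies lower, and our order and factor higher.

The flask gives E at 64.8%, order 1.5, factor 2.53. The answer E belongs to the moment asked: at 80.0 s this flask holds more Q.E.L, 42.3%, than E, 36.9%. We use s once more at a converted fraction of 0.7 of the Q in this flask, now letting L fall as it is taken: Q.E.L is the charge of L times one minus the exponential of minus s times the X made. Taking X as the Q converted, this gives 138 µM, or 46.0% of the catalyst. At that conversion, reached at 92.6 s, the flask reads 44.5% of its catalyst as Q.E.L.

(The numbers are invented; what happens was integrated by code.)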